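**Plan**

- Retrosynthetic cuts, in order: (a) the C8–CH2 bond between ring A and the acylphloroglucinol; (b) the C3–O bond; (c) the pyran ring C at C3–C4 and O1–C2, after a formyl helper has been placed on C3.
- Enabling feature: O1 and C4 sit on the neighbouring ring A carbons C8a and C4a (a phloroglucinol salicylaldehyde), and C2 (bearing catechol ring B) and C3 are the β- and α-carbons of a cinnamaldehyde. An amine-catalysed oxa-Michael addition (O1–C2) followed by aldol closure of C3 onto C4 therefore builds ring C in one operation.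
- Forward: rings A and B enter as aldehydes and ring C is closed in step 3. The C3 formyl helper is then excised (step 4) and the C3 hydroxyl installed (step 5). The acylphloroglucinol is made separately (steps 6–10), joined at C8 through its ortho-quinone methide (step 11), and all benzyl ethers are removed (step 12).
- Stereochemistry: C2 comes from the (S)-diarylprolinol silyl ether catalyst in step 3; C3 comes from hydroboration anti to the C2 aryl group in step 5 (2,3-trans).

Key step: step 3

Remark (assumption): in step 7 the hydroxyl of 12 that lies between the acetyl and the C-methyl group (doubly flanked and chelated) is taken to be the least reactive, so that dibenzylation leaves it free for the later O-methylation.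

**Step 1**
Reactants: 1 2,4,6-trihydroxybenzaldehyde
Product: 2 2,4-bis(benzyloxy)-6-hydroxybenzaldehyde
Conditions: BnBr (2.05 equiv), K2CO3 (2.1 equiv), DMF, 0 °C to rt
Reagents that add atoms: benzyl bromide, BrCc1ccccc1
Why: Williamson etherification alkylates the para hydroxyl and one of the two equivalent ortho hydroxyls, while the last ortho hydroxyl is held in a hydrogen bond to the formyl group and stays free as the future O1.

**Step 2**
Reactants: 3 3,4-bis(benzyloxy)benzaldehyde
Product: 4 (2E)-3-[3,4-bis(benzyloxy)phenyl]prop-2-enal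
Conditions: Ph3P=CHCHO (1.1 equiv), toluene, 80 °C
Reagents that add atoms: (triphenylphosphoranylidene)acetaldehyde, O=CC=P(c1ccccc1)(c1ccccc1)c1ccccc1
Why: Wittig olefination with a stabilised ylide should give the E-enal, which supplies C2, C3 and the removable formyl carbon.

**Step 3**
Reactants: 2 2,4-bis(benzyloxy)-6-hydroxybenzaldehyde; 4 (2E)-3-[3,4-bis(benzyloxy)phenyl]prop-2-enal
Product: 7 (2R)-5,7-bis(benzyloxy)-2-[3,4-bis(benzyloxy)phenyl]-2H-chromene-3-carbaldehyde, via oxa-Michael enamine 5 (not isolated), via aldol enamine 6 (not isolated)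
Conditions: 4 (1.2 equiv), (S)-2-[diphenyl(trimethylsilyloxy)methyl]pyrrolidine (20 mol %), 2-nitrobenzoic acid (20 mol %), 4 Å MS, toluene, rt
Reagents that add atoms: none
Why: The secondary amine condenses with enal 4 to an E-iminium ion, the phenol of 2 adds to its β-carbon (future C2) to give enamine 5, and the enamine α-carbon (future C3) attacks the ortho formyl carbon (future C4) in an intramolecular aldol reaction; loss of water from 6 and hydrolysis release 7 and the catalyst. The closest known reaction type is the diarylprolinol silyl ether-catalysed domino oxa-Michael/aldol condensation of salicylaldehydes with cinnamaldehydes to 2-aryl-2H-chromene-3-carbaldehydes. Ring C (O1, C2, C3, C4, C4a, C8a) closes in a 6-exo-trig (enolexo) aldol mode. The only new stereocenter, C2, is set in the oxa-Michael step by the catalyst: the diphenyl(trimethylsilyloxy)methyl group of the (S)-catalyst shields one face of the s-trans E-iminium ion, and attack of the phenol on the open face is expected to give the (2R) configuration. The step needs O- over C-attack, 1,4- over 1,2-addition and a single direction of ring closure; these are secured by the benzyl ethers at O5 and O7, which leave only the phenol ortho to the formyl group free, and by the irreversible dehydration, which drains the reversible oxa-Michael adducts through the one able to cyclise. The formyl group on C3 is the activating group of the event and is removed in step 4.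

**Step 4**
Reactants: 7 (2R)-5,7-bis(benzyloxy)-2-[3,4-bis(benzyloxy)phenyl]-2H-chromene-3-carbaldehyde
Product: 8 (2S)-5,7-bis(benzyloxy)-2-[3,4-bis(benzyloxy)phenyl]-2H-chromene
Conditions: RhCl(PPh3)3 (1.1 equiv), toluene, 80 °C, Ar
Reagents that add atoms: none
Why: Tsuji–Wilkinson decarbonylation (oxidative addition of the formyl C–H bond to monovalent rhodium, CO extrusion, reductive elimination) replaces the C3 formyl group by hydrogen and leaves the C3=C4 bond and C2 untouched.

**Step 5**
Reactants: 8 (2S)-5,7-bis(benzyloxy)-2-[3,4-bis(benzyloxy)phenyl]-2H-chromene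
Product: 10 (2R,3S)-5,7-bis(benzyloxy)-2-[3,4-bis(benzyloxy)phenyl]-3,4-dihydro-2H-chromen-3-ol, via alkylborane 9 (not isolated)
Conditions: BH3·THF (2 equiv), THF, 0 °C to rt; then 3 M NaOH, 30% H2O2, 0 °C
Reagents that add atoms: hydrogen peroxide, OO
Why: Hydroboration–oxidation places boron on C3 (styrene-type and allylic-ether polarisation of C3=C4) on the face anti to the C2 aryl group, and oxidation with retention should give the 2,3-trans alcohol, so that C3 is set by substrate control.

**Step 6**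
Reactants: 11 2-methylbenzene-1,3,5-triol
Product: 12 1-(2,4,6-trihydroxy-3-methylphenyl)ethan-1-one
Conditions: AcCl (1.1 equiv), AlCl3 (3.5 equiv), CH2Cl2–PhNO2, 0 °C to rt; then aq. HCl
Reagents that add atoms: acetyl chloride, CC(Cl)=O
Why: Friedel–Crafts C-acylation gives a single ketone because the two free ring positions of 11 are equivalent and the first acyl group deactivates the ring.

**Step 7**
Reactants: 12 1-(2,4,6-trihydroxy-3-methylphenyl)ethan-1-one
Product: 13 1-[4,6-bis(benzyloxy)-2-hydroxy-3-methylphenyl]ethan-1-one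
Conditions: BnBr (2.05 equiv), K2CO3 (2.1 equiv), acetone, reflux
Reagents that add atoms: benzyl bromide, BrCc1ccccc1
Why: Williamson etherification should take the para hydroxyl and the less hindered ortho hydroxyl, leaving the chelated hydroxyl between the acetyl and methyl groups free.

**Step 8**
Reactants: 13 1-[4,6-bis(benzyloxy)-2-hydroxy-3-methylphenyl]ethan-1-one
Product: 14 1-[4,6-bis(benzyloxy)-2-methoxy-3-methylphenyl]ethan-1-one
Conditions: MeI (3 equiv), K2CO3 (2 equiv), DMF, 50 °C
Reagents that add atoms: iodomethane, CI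
Why: Williamson O-methylation of the one remaining phenol under forcing conditions places the methoxy group between the acetyl and methyl groups.

**Step 9**
Reactants: 14 1-[4,6-bis(benzyloxy)-2-methoxy-3-methylphenyl]ethan-1-one
Product: 15 1-(4,6-dihydroxy-2-methoxy-3-methylphenyl)ethan-1-one
Conditions: H2 (1 atm), 10% Pd/C, EtOAc–MeOH, rt
Reagents that add atoms: none
Why: Hydrogenolysis cleaves the two benzyl ethers, while the hindered aryl ketone and the methyl ether should survive these mild conditions.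

**Step 10**
Reactants: 15 1-(4,6-dihydroxy-2-methoxy-3-methylphenyl)ethan-1-one
Product: 16 1-{3-[(dimethylamino)methyl]-2,4-dihydroxy-6-methoxy-5-methylphenyl}ethan-1-one
Conditions: 37% aq. CH2O (1.2 equiv), 40% aq. Me2NH (1.2 equiv), EtOH, rt
Reagents that add atoms: formaldehyde, C=O; dimethylamine, CNC
Why: The phenol Mannich reaction can only take place at the single unsubstituted ring carbon, which lies between the two hydroxyls, and stores the bridging CH2 as a stable ortho-quinone methide precursor.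

**Step 11**
Reactants: 10 (2R,3S)-5,7-bis(benzyloxy)-2-[3,4-bis(benzyloxy)phenyl]-3,4-dihydro-2H-chromen-3-ol; 16 1-{3-[(dimethylamino)methyl]-2,4-dihydroxy-6-methoxy-5-methylphenyl}ethan-1-one
Product: 18 1-[3-({(2R,3S)-5,7-bis(benzyloxy)-2-[3,4-bis(benzyloxy)phenyl]-3-hydroxy-3,4-dihydro-2H-chromen-8-yl}methyl)-2,4-dihydroxy-6-methoxy-5-methylphenyl]ethan-1-one, via ortho-quinone methide 17 (not isolated)
Conditions: 10 (1.2 equiv), 1,4-dioxane–AcOH (10:1), 90 °C, Ar
Reagents that add atoms: none
Why: Thermal loss of Me2NH from 16 gives ortho-quinone methide 17, which in its acid-activated form undergoes Friedel–Crafts alkylation at C8 of ring A of 10, the position preferred in electrophilic substitution of 5,7-di-O-benzyl flavans because C6 is flanked by two benzyloxy groups.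

**Step 12**
Reactants: 18 1-[3-({(2R,3S)-5,7-bis(benzyloxy)-2-[3,4-bis(benzyloxy)phenyl]-3-hydroxy-3,4-dihydro-2H-chromen-8-yl}methyl)-2,4-dihydroxy-6-methoxy-5-methylphenyl]ethan-1-one
Product: 19 pilosanol N
Conditions: H2 (1 atm), 20% Pd(OH)2/C, THF–MeOH, rt
Reagents that add atoms: none
Why: Global hydrogenolysis removes the four benzyl aryl ethers without touching C2, C3, the diarylmethane bridge, the methyl ether or the chelated ketone.

**Compound list**

1 | 2,4,6-trihydroxybenzaldehyde | O=Cc1c(O)cc(O)cc1O | starting material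
2 | 2,4-bis(benzyloxy)-6-hydroxybenzaldehyde | O=Cc1c(O)cc(OCc2ccccc2)cc1OCc1ccccc1 | intermediate
3 | 3,4-bis(benzyloxy)benzaldehyde | O=Cc1ccc(OCc2ccccc2)c(OCc2ccccc2)c1 | starting material
4 | (2E)-3-[3,4-bis(benzyloxy)phenyl]prop-2-enal | O=C/C=C/c1ccc(OCc2ccccc2)c(OCc2ccccc2)c1 | intermediate
5 | 2-{[(1S,2E)-1-[3,4-bis(benzyloxy)phenyl]-3-{(2S)-2-[diphenyl(trimethylsilyloxy)methyl]pyrrolidin-1-yl}prop-2-en-1-yl]oxy}-4,6-bis(benzyloxy)benzaldehyde (oxa-Michael adduct as its catalyst enamine) | C[Si](C)(C)OC(c1ccccc1)(c1ccccc1)[C@@H]1CCCN1/C=C/[C@H](Oc1cc(OCc2ccccc2)cc(OCc2ccccc2)c1C=O)c1ccc(OCc2ccccc2)c(OCc2ccccc2)c1 | intermediate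
6 | (2R)-5,7-bis(benzyloxy)-2-[3,4-bis(benzyloxy)phenyl]-3-({(2S)-2-[diphenyl(trimethylsilyloxy)methyl]pyrrolidin-1-yl}methylidene)-3,4-dihydro-2H-chromen-4-ol (aldol adduct as its catalyst enamine; C4 and enamine geometry not defined) | C[Si](C)(C)OC(c1ccccc1)(c1ccccc1)[C@@H]1CCCN1C=C1C(O)c2c(OCc3ccccc3)cc(OCc3ccccc3)cc2O[C@@H]1c1ccc(OCc2ccccc2)c(OCc2ccccc2)c1 | intermediate
7 | (2R)-5,7-bis(benzyloxy)-2-[3,4-bis(benzyloxy)phenyl]-2H-chromene-3-carbaldehyde | O=CC1=Cc2c(OCc3ccccc3)cc(OCc3ccccc3)cc2O[C@@H]1c1ccc(OCc2ccccc2)c(OCc2ccccc2)c1 | intermediate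
8 | (2S)-5,7-bis(benzyloxy)-2-[3,4-bis(benzyloxy)phenyl]-2H-chromene (same spatial arrangement at C2 as in 7 and 10; the descriptor changes only through the CIP rank of C3) | C1=Cc2c(OCc3ccccc3)cc(OCc3ccccc3)cc2O[C@@H]1c1ccc(OCc2ccccc2)c(OCc2ccccc2)c1 | intermediate
9 | [(2S,3S)-5,7-bis(benzyloxy)-2-[3,4-bis(benzyloxy)phenyl]-3,4-dihydro-2H-chromen-3-yl]borane (2,3-trans) | B[C@H]1Cc2c(OCc3ccccc3)cc(OCc3ccccc3)cc2O[C@@H]1c1ccc(OCc2ccccc2)c(OCc2ccccc2)c1 | intermediate
10 | (2R,3S)-5,7-bis(benzyloxy)-2-[3,4-bis(benzyloxy)phenyl]-3,4-dihydro-2H-chromen-3-ol (5,7,3',4'-tetra-O-benzyl-(+)-catechin) | O[C@H]1Cc2c(OCc3ccccc3)cc(OCc3ccccc3)cc2O[C@@H]1c1ccc(OCc2ccccc2)c(OCc2ccccc2)c1 | intermediate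
11 | 2-methylbenzene-1,3,5-triol | Cc1c(O)cc(O)cc1O | starting material
12 | 1-(2,4,6-trihydroxy-3-methylphenyl)ethan-1-one | CC(=O)c1c(O)cc(O)c(C)c1O | intermediate
13 | 1-[4,6-bis(benzyloxy)-2-hydroxy-3-methylphenyl]ethan-1-one | CC(=O)c1c(OCc2ccccc2)cc(OCc2ccccc2)c(C)c1O | intermediate
14 | 1-[4,6-bis(benzyloxy)-2-methoxy-3-methylphenyl]ethan-1-one | CC(=O)c1c(OCc2ccccc2)cc(OCc2ccccc2)c(C)c1OC | intermediate
15 | 1-(4,6-dihydroxy-2-methoxy-3-methylphenyl)ethan-1-one | CC(=O)c1c(O)cc(O)c(C)c1OC | intermediate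
16 | 1-{3-[(dimethylamino)methyl]-2,4-dihydroxy-6-methoxy-5-methylphenyl}ethan-1-one | CC(=O)c1c(O)c(CN(C)C)c(O)c(C)c1OC | intermediate
17 | 4-acetyl-3-hydroxy-5-methoxy-6-methyl-2-methylidenecyclohexa-3,5-dien-1-one (ortho-quinone methide) | CC(=O)C1=C(O)C(=C)C(=O)C(C)=C1OC | intermediate
18 | 1-[3-({(2R,3S)-5,7-bis(benzyloxy)-2-[3,4-bis(benzyloxy)phenyl]-3-hydroxy-3,4-dihydro-2H-chromen-8-yl}methyl)-2,4-dihydroxy-6-methoxy-5-methylphenyl]ethan-1-one | COc1c(C)c(O)c(Cc2c(OCc4ccccc4)cc(OCc4ccccc4)c3c2O[C@H](c2ccc(OCc4ccccc4)c(OCc4ccccc4)c2)[C@@H](O)C3)c(O)c1C(C)=O | intermediate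
19 | pilosanol N, 1-[3-({(2R,3S)-2-(3,4-dihydroxyphenyl)-3,5,7-trihydroxy-3,4-dihydro-2H-chromen-8-yl}methyl)-2,4-dihydroxy-6-methoxy-5-methylphenyl]ethan-1-one | COc1c(C)c(O)c(Cc2c(O)cc(O)c3c2O[C@H](c2ccc(O)c(O)c2)[C@@H](O)C3)c(O)c1C(C)=O | target

**Step count and risks**

Total steps: 12. Longest linear sequence: 7 (steps 6 to 12).

Steps most likely to fail:

1. Step 3. Iminium formation and oxa-Michael addition may be slow because both partners are electron-rich, and reversible oxa-Michael addition or an uncatalysed background reaction may erode the enantioselectivity. The fallback sets out from 2 and 4 and returns at 8. Wittig methylenation of 2 (Ph3P=CH2 from methyltriphenylphosphonium bromide and KOtBu, 2.2 equiv, THF) would give 3,5-bis(benzyloxy)-2-ethenylphenol F1. 1,2-Reduction of 4 (NaBH4, CeCl3·7H2O, MeOH) would give (2E)-3-[3,4-bis(benzyloxy)phenyl]prop-2-en-1-ol F2, which is converted (ClCO2Me, pyridine) to (2E)-3-[3,4-bis(benzyloxy)phenyl]prop-2-en-1-yl methyl carbonate F3. Branch-selective, enantioselective allylic etherification of the lithium phenoxide of F1 with F3 ([Ir(cod)Cl]2, a BINOL-derived chiral phosphoramidite ligand of the enantiomer leading to the (S)-ether, THF) would give 1,5-bis(benzyloxy)-3-{[(1S)-1-[3,4-bis(benzyloxy)phenyl]prop-2-en-1-yl]oxy}-2-ethenylbenzene F4. Ring-closing metathesis of F4 (second-generation Grubbs catalyst, CH2Cl2, 40 °C) closes the same C3=C4 bond and gives 8, so that step 4 is bypassed as well.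

2. Step 4. At the temperature needed for CO extrusion the 2H-chromene may racemise at C2 by reversible 6π ring opening, the double bond may migrate to the 4H-chromene, or decarbonylation may stay incomplete.

3. Step 11. The aryl ether may be too weak a nucleophile, so that ortho-quinone methide 17 oligomerises, or attack may occur partly at C6. The fallback sets out from 10 and returns at 18. Bromination with NBS (CH2Cl2, −20 °C), a reaction type known to go to C8 of tetra-O-benzylcatechin, would give (2R,3S)-5,7-bis(benzyloxy)-2-[3,4-bis(benzyloxy)phenyl]-8-bromo-3,4-dihydro-2H-chromen-3-ol F5. Treatment with n-BuLi (2.2 equiv, THF, −78 °C; alkoxide formation, then bromine–lithium exchange) and DMF would give (2R,3S)-5,7-bis(benzyloxy)-2-[3,4-bis(benzyloxy)phenyl]-3-hydroxy-3,4-dihydro-2H-chromene-8-carbaldehyde F6. NaBH4 would give (2R,3S)-5,7-bis(benzyloxy)-2-[3,4-bis(benzyloxy)phenyl]-8-(hydroxymethyl)-3,4-dihydro-2H-chromen-3-ol F7. Its 2,4,6-trioxygenated benzyl cation (Sc(OTf)3 cat., CH2Cl2, 0 °C) would be captured by the single free ring position of acylphloroglucinol 15 (used in excess) to give 18, with the site of attachment fixed on both partners.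

**Further compounds**

F1 | step 3 | 3,5-bis(benzyloxy)-2-ethenylphenol | C=Cc1c(O)cc(OCc2ccccc2)cc1OCc1ccccc1
F2 | step 3 | (2E)-3-[3,4-bis(benzyloxy)phenyl]prop-2-en-1-ol | OC/C=C/c1ccc(OCc2ccccc2)c(OCc2ccccc2)c1
F3 | step 3 | (2E)-3-[3,4-bis(benzyloxy)phenyl]prop-2-en-1-yl methyl carbonate | COC(=O)OC/C=C/c1ccc(OCc2ccccc2)c(OCc2ccccc2)c1
F4 | step 3 | 1,5-bis(benzyloxy)-3-{[(1S)-1-[3,4-bis(benzyloxy)phenyl]prop-2-en-1-yl]oxy}-2-ethenylbenzene | C=C[C@H](Oc1cc(OCc2ccccc2)cc(OCc2ccccc2)c1C=C)c1ccc(OCc2ccccc2)c(OCc2ccccc2)c1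
F5 | step 11 | (2R,3S)-5,7-bis(benzyloxy)-2-[3,4-bis(benzyloxy)phenyl]-8-bromo-3,4-dihydro-2H-chromen-3-ol | O[C@H]1Cc2c(OCc3ccccc3)cc(OCc3ccccc3)c(Br)c2O[C@@H]1c1ccc(OCc2ccccc2)c(OCc2ccccc2)c1
F6 | step 11 | (2R,3S)-5,7-bis(benzyloxy)-2-[3,4-bis(benzyloxy)phenyl]-3-hydroxy-3,4-dihydro-2H-chromene-8-carbaldehyde | O[C@H]1Cc2c(OCc3ccccc3)cc(OCc3ccccc3)c(C=O)c2O[C@@H]1c1ccc(OCc2ccccc2)c(OCc2ccccc2)c1
F7 | step 11 | (2R,3S)-5,7-bis(benzyloxy)-2-[3,4-bis(benzyloxy)phenyl]-8-(hydroxymethyl)-3,4-dihydro-2H-chromen-3-ol | O[C@H]1Cc2c(OCc3ccccc3)cc(OCc3ccccc3)c(CO)c2O[C@@H]1c1ccc(OCc2ccccc2)c(OCc2ccccc2)c1
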